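**Retrosynthetic overview**

1. Target ⇒ γ-lactone by acyl substitution of the C6 hydroxyl on a C12 acid (step 24); 3(2H)-furanone by cyclodehydration of O10 onto the C3 ketone of a 1,3-diketone (step 22); C8 tiglate by esterification (step 19).
2. Ten-membered ketone 29 ⇒ anionic oxy-Cope rearrangement of cyclohexenol 26 (forms C1–C10, breaks C3–C8). The strategy rests on C3 and C8: they are 1,6-related across the ten-membered ring C1–C10 but adjacent in the carvone ring C3–C8, and C2=C1 and C9=C10 are the two vinyl arms of a 1,5-diene.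
3. 26 ⇒ bis(alkenyl iodide) 25 (copper-catalysed etherification) ⇒ two acetylide additions to the C3 and C8 carbonyls of oxidised (S)-carvone. O12 comes from ene chlorination, O8 from enolate hydroxylation, O15 from SeO2, O6 from vinylogous Rubottom oxidation and ketone reduction.
4. Ring order: six-membered carbocycle (carvone) → ten-membered carbocycle (step 17) → furanone (step 22) → lactone (step 24).

Key step: step 17

Remark: germacrane numbering is used for all compounds (six-membered intermediates: ring atoms C3–C8, C15 on C4, side chain C11–C13 on C7). PMB = 4-methoxybenzyl, TES = triethylsilyl, TBS = tert-butyldimethylsilyl, TMS = trimethylsilyl.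
Assumption: the target is taken exactly as drawn, with O6, C11 and O8 on one face of the ring (6,7-cis-fused lactone), and every stereocontrolling step is designed for this configuration.
Remark: O10 and O1 are carried as PMB ethers, and C15 and C12 are oxygenated before the rearrangement, because after it the C4=C5 alkene is conjugated and no longer open to allylic oxidation.

**Step 1**
Reactants: 1 (S)-(+)-carvone
Product: 2 (S)-5-(3-chloroprop-1-en-2-yl)-2-methylcyclohex-2-en-1-one (12-chlorocarvone)
Conditions: Ca(OCl)2, CO2 (dry ice), CH2Cl2/H2O, 0 °C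
Reagents that add atoms: calcium hypochlorite, [Ca+2].[O-]Cl.[O-]Cl
Why: Ene-type allylic chlorination by HOCl takes place only at the electron-rich 1,1-disubstituted alkene (the enone alkene is inert), and the allylic shift across the symmetrical 2-propenyl unit is degenerate, so C7 is untouched.

**Step 2**
Reactants: 2 12-chlorocarvone; 3 4-methoxybenzyl alcohol
Product: 4 (S)-5-[3-(4-methoxybenzyloxy)prop-1-en-2-yl]-2-methylcyclohex-2-en-1-one
Conditions: Ag2O, Bu4NI (cat.), CH2Cl2, rt, dark
Reagents that add atoms: 4-methoxybenzyl alcohol (3), COc1ccc(CO)cc1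
Why: Silver(I)-oxide-promoted Williamson etherification of the primary allylic chloride needs no free alkoxide, so the dienolate and its intramolecular C-alkylation are avoided; either terminus of the 2-substituted allyl unit gives the same ether.

**Step 3**
Reactants: 4 PMB ether
Product: 6 8-hydroxy ketone (OH trans to the C7 side chain), via lithium dienolate 5 (not isolated)
Conditions: LDA, THF, −78 °C; then 2-(phenylsulfonyl)-3-phenyloxaziridine, −78 °C; aq. NH4Cl
Reagents that add atoms: 2-(phenylsulfonyl)-3-phenyloxaziridine, O=S(=O)(N1OC1c1ccccc1)c1ccccc1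
Why: Kinetic deprotonation gives the cross-conjugated C8 enolate, and Davis enolate hydroxylation occurs anti to the neighbouring C7 side chain; the C8 centre is erased in step 7.

**Step 4**
Reactants: 6 8-hydroxy ketone
Product: 7 C8 triethylsilyl ether
Conditions: TESCl, imidazole, DMF, 0 °C
Reagents that add atoms: chlorotriethylsilane, CC[Si](Cl)(CC)CC
Why: Standard silylation of the secondary acyloin hydroxyl gives a bulky, non-chelating ether that leaves the C3 carbonyl open to axial attack.

**Step 5**
Reactants: 7 C8 silyl ether; 8 trimethylsilylacetylene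
Product: 10 C3 methyl ether carrying the C3 (trimethylsilyl)ethynyl group (alkynyl trans and OMe cis to the C7 side chain), via lithium alkoxide 9 (not isolated)
Conditions: 8, n-BuLi, THF, −78 °C; add 7; then MeOTf, −78 → 0 °C
Reagents that add atoms: trimethylsilylacetylene (8), C[Si](C)(C)C#C; methyl triflate, COS(=O)(=O)C(F)(F)F
Why: 1,2-Addition of the slim lithium acetylide follows the axial trajectory trans to the equatorial C7 side chain (as in other carvone additions) and sets C3, and the lithium alkoxide is O-methylated in situ (Williamson-type alkylation).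

**Step 6**
Reactants: 10 C3 methyl ether
Product: 11 C8 secondary alcohol
Conditions: HF·pyridine, pyridine, THF, 0 °C
Reagents that add atoms: none
Why: Buffered HF·pyridine cleaves the secondary triethylsilyl ether while the C-silyl alkyne, the PMB ether and the tertiary methyl ether are stable.

**Step 7**
Reactants: 11 C8 alcohol
Product: 12 C8 ketone (α-methoxy ketone)
Conditions: Dess–Martin periodinane, NaHCO3, CH2Cl2, rt
Reagents that add atoms: none
Why: Dess–Martin oxidation of the secondary alcohol is buffered and non-epimerising, which matters because C7–H is the only α-hydrogen.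

**Step 8**
Reactants: 12 C8 ketone; 13 1-propynylmagnesium bromide
Product: 14 C8 tertiary alcohol (OH trans, 1-propynyl cis to the C7 side chain; the two alkynyl arms trans)
Conditions: 13 (0.5 M in THF), THF, −78 → −20 °C; aq. NH4Cl
Reagents that add atoms: 1-propynylmagnesium bromide (13), CC#C[Mg]Br
Why: Grignard 1,2-addition of the small sp nucleophile occurs axially, anti to the pseudoaxial alkynyl group on C3 and on the face that carries only an axial hydrogen at C6, in line with chelation by the in-plane C3 methoxy group, which places propynyl cis to the C7 side chain.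

**Step 9**
Reactants: 14 C8 tertiary alcohol
Product: 16 C15 enal (C4-formyl), via allylic alcohol 15 (not isolated)
Conditions: SeO2 (cat.), t-BuOOH, CH2Cl2, rt; filter; MnO2, CH2Cl2, rt
Reagents that add atoms: tert-butyl hydroperoxide, CC(C)(C)OO
Why: Riley allylic oxidation (ene reaction, then [2,3] shift) attacks the methyl on the more substituted end of the trisubstituted ring alkene, which is more nucleophilic than the 1,1-disubstituted alkene deactivated by its allylic PMB ether, and MnO2 converges alcohol and aldehyde to the enal.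

**Step 10**
Reactants: 16 C15 enal
Product: 18 6-hydroxy enal (OH expected trans to the C7 side chain), via bis-silyl dienol ether 17 (not isolated)
Conditions: TMSOTf, Et3N, CH2Cl2, −78 → 0 °C; dimethyldioxirane (acetone solution), −78 °C; aq. citric acid
Reagents that add atoms: dimethyldioxirane, CC1(C)OO1
Why: In this vinylogous Rubottom oxidation, soft enolisation of the enal can only remove a C6 hydrogen (C3 is quaternary), and the dioxirane epoxidises the distal C5=C6 bond rather than the hindered C15=C4 bond, collapsing to the γ-hydroxy enal; the C6 configuration is reset in step 11.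

**Step 11**
Reactants: 18 6-hydroxy enal
Product: 20 6,8,15-triol (C6–OH cis to the C7 side chain), via 6-oxo enal 19 (not isolated)
Conditions: Dess–Martin periodinane, NaHCO3, CH2Cl2, 0 °C; then NaBH4, CeCl3·7H2O, MeOH, −78 °C
Reagents that add atoms: none
Why: Dess–Martin oxidation gives the 6-oxo enal and Luche 1,2-reduction reduces both carbonyls, hydride reaching C6 from the face away from the axial C8 propynyl group and the C7 side chain, so the C6 hydroxyl ends cis to the side chain as the lactone requires.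

**Step 12**
Reactants: 20 triol
Product: 21 6,15-bis-TBS ether (C8–OH free)
Conditions: TBSOTf, 2,6-lutidine, CH2Cl2, −78 °C
Reagents that add atoms: tert-butyldimethylsilyl triflate, CC(C)(C)[Si](C)(C)OS(=O)(=O)C(F)(F)F
Why: Silyl triflate silylation at −78 °C protects the primary and the secondary allylic hydroxyl and leaves the hindered tertiary propargylic alcohol free for the directed reduction in step 15.

**Step 13**
Reactants: 21 bis-TBS ether
Product: 22 terminal alkyne (C3 ethynyl)
Conditions: K2CO3 (cat.), MeOH, 0 °C → rt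
Reagents that add atoms: none
Why: Base-catalysed methanolysis cleaves only the alkynyl C–Si bond (protodesilylation); the silyl ethers are stable.

**Step 14**
Reactants: 22 terminal alkyne
Product: 23 (E)-alkenylstannane on C3
Conditions: Bu3SnH, PdCl2(PPh3)2 (cat.), THF, 0 °C
Reagents that add atoms: tributyltin hydride, CCCC[SnH](CCCC)CCCC
Why: Palladium-catalysed syn hydrostannation of the terminal alkyne places tin on the terminal carbon, away from quaternary C3, giving the E-stannane; the hindered internal alkyne reacts more slowly.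

**Step 15**
Reactants: 23 alkenylstannane
Product: 25 bis(alkenyl iodide) (C3: (E)-2-iodovinyl; C8: (Z)-2-iodoprop-1-enyl with iodine cis to C8), via sodium alkenylalanate 24 (not isolated)
Conditions: Red-Al, THF, 0 °C; then I2, −78 → 0 °C; Rochelle salt, Na2S2O3
Reagents that add atoms: iodine, II
Why: Alkoxide-directed trans-hydroalumination of the propargylic alcohol delivers hydride to C9 and aluminium to C10 in a five-membered alanate, so iodinolysis with retention gives the Z-iodide, and iododestannylation with retention gives the E-iodide in the same flask.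

**Step 16**
Reactants: 25 bis(alkenyl iodide); 3 4-methoxybenzyl alcohol
Product: 26 oxy-Cope precursor: trans-1,2-dialkenylcyclohex-3-en-1-ol with C3 (E)-2-(PMB-oxy)vinyl and OMe, C8 (Z)-2-(PMB-oxy)prop-1-enyl (O10 cis to C8) and OH
Conditions: CuI, 3,4,7,8-tetramethyl-1,10-phenanthroline, Cs2CO3, toluene, 80 °C
Reagents that add atoms: 4-methoxybenzyl alcohol (3), COc1ccc(CO)cc1
Why: Copper-catalysed C–O cross-coupling of alkenyl iodides with a primary alcohol (Ullmann-type O-vinylation) proceeds with retention of alkene geometry at both arms.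

**Step 17**
Reactants: 26 oxy-Cope precursor
Product: 29 ten-membered C8 ketone ((2Z,4Z)-diene; C2=C3 methyl enol ether; 1-OPMB; 10-methyl-10-OPMB), via potassium alkoxide 27 (not isolated), via potassium enolate 28 (not isolated)
Conditions: KHMDS, 18-crown-6, THF, −78 → 0 °C; AcOH/THF, −78 °C
Reagents that add atoms: none
Why: Deprotonation gives alkoxide 27, whose O8–K bond weakens the C3–C8 bond, and the 1,5-diene C10=C9–C8–C3–C2=C1 undergoes a concerted [3,3] shift (anionic oxy-Cope rearrangement; closest precedent is the ring expansion of 1,2-divinylcyclohexanolates to cyclodec-5-enones) that forms C1–C10 while C3–C8 breaks, giving enolate 28 and, after cold protonation at C9, ketone 29. The ten-membered ring is closed by this four-atom ring expansion inside the six-centre transition state, not by an end-to-end cyclisation. The trans-diequatorial arms on C8 and C3 allow only the chair that is trans-fused to the cyclohexene (ring bonds C8–C7 and C3–C4 equatorial, O8 and OMe axial), so the C2=C3 enol ether forms Z and C4=C5 stays Z. C10 is set by this chair together with the geometry of the C9=C10 enol ether (O10 cis to C8 and therefore axial, methyl equatorial), and C1 by the E geometry of C1=C2 (O1 equatorial), this centre being oxidised later. The step needs selectivity for the C2=C1 arm over the 2-propenyl arm on C7, which is also 1,5-related to C9=C10, and over E1cB loss of the C10 ether from enolate 28; the first rests on the much weaker C3–C8 bond (quaternary, allylic to two alkenes, α-oxygenated), the second on reaction at or below 0 °C and quench at −78 °C.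

**Step 18**
Reactants: 29 ten-membered ketone
Product: 30 C8 alcohol (OH cis to the C7 side chain)
Conditions: L-Selectride, THF, −78 °C
Reagents that add atoms: none
Why: Reduction with a bulky trialkylborohydride should occur from the ring periphery on the face away from the C7 side chain, giving the C8 alcohol cis to it as in the target; the enol ether and ether groups are inert.

**Step 19**
Reactants: 30 C8 alcohol; 31 tiglic acid
Product: 32 C8 tiglate
Conditions: 2,4,6-trichlorobenzoyl chloride, Et3N, DMAP, toluene, rt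
Reagents that add atoms: tiglic acid (31), C/C=C(\C)C(=O)O
Why: Yamaguchi esterification through the mixed anhydride acylates the hindered secondary alcohol under basic conditions that spare the acid-labile dienol ether and keep the E-configured tiglate.

**Step 20**
Reactants: 32 tiglate
Product: 33 C3 ketone (enone with C4=C5; C2 methylene)
Conditions: oxalic acid (0.1 M aq.), THF, 0 °C → rt
Reagents that add atoms: water, O
Why: Mild acid hydrolysis of the methyl enol ether (protonation at C2 gives the only oxygen-stabilised cation) unveils the C3 ketone, and silyl and PMB ethers survive dilute oxalic acid.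

**Step 21**
Reactants: 33 C3 ketone
Product: 34 1,10,12-triol
Conditions: DDQ, CH2Cl2/pH 7 buffer, 0 °C → rt
Reagents that add atoms: none
Why: DDQ cleaves all three PMB ethers oxidatively (benzylic hydride abstraction, then hydrolysis), which is possible now that no enol ether remains; silyl ethers, enone and tiglate are inert.

**Step 22**
Reactants: 34 triol
Product: 36 furanone 12-aldehyde, via 1,3-diketone aldehyde 35 (not isolated)
Conditions: IBX, DMSO, rt; then p-TsOH·H2O (cat.), CH2Cl2, rt
Reagents that add atoms: none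
Why: IBX oxidises the secondary C1 alcohol and the primary allylic C12 alcohol without cleaving the 1,2-diol, and acid closes the 3(2H)-furanone by 5-exo-trig addition of the tertiary C10 hydroxyl to the C3 ketone followed by dehydration (cyclodehydration of an α′-hydroxy-1,3-diketone).

**Step 23**
Reactants: 36 furanone aldehyde
Product: 37 furanone 12-carboxylic acid (acrylic acid on C7)
Conditions: NaClO2, NaH2PO4, 2-methyl-2-butene, t-BuOH/H2O, 0 °C
Reagents that add atoms: sodium chlorite, [Na+].[O-]Cl=O
Why: Pinnick oxidation converts the 2-substituted acrolein into the acrylic acid chemoselectively, the scavenger removing hypochlorous acid before it adds to the alkenes.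

**Step 24**
Reactants: 37 acid
Product: 39 target CNP0269689.6, via dihydroxy acid 38 (not isolated)
Conditions: HF·pyridine, THF, 0 °C → rt
Reagents that add atoms: none
Why: Fluoride cleaves both silyl ethers, and the freed C6 hydroxyl, cis to the C7 acrylic acid, lactonises under the acidic conditions (5-exo-trig acyl substitution with retention at C6) to the α-methylene-γ-lactone, leaving the C15 alcohol free.

**Compound list**

1 | (S)-(+)-carvone | CC1=CC[C@@H](CC1=O)C(C)=C | starting material
2 | (S)-5-(3-chloroprop-1-en-2-yl)-2-methylcyclohex-2-en-1-one | CC1=CC[C@@H](CC1=O)C(CCl)=C | intermediate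
3 | 4-methoxybenzyl alcohol | COc1ccc(CO)cc1 | starting material
4 | (S)-5-[3-(4-methoxybenzyloxy)prop-1-en-2-yl]-2-methylcyclohex-2-en-1-one | CC1=CC[C@@H](CC1=O)C(COCc2ccc(OC)cc2)=C | intermediate
5 | lithium cross-conjugated dienolate of 4 (C8=C3–O–Li) | CC1=CC[C@@H](C=C1[O-])C(COCc2ccc(OC)cc2)=C.[Li+] | intermediate (not isolated)
6 | 8-hydroxy ketone; OH trans to the C7 side chain | CC1=CC[C@@H]([C@@H](O)C1=O)C(COCc2ccc(OC)cc2)=C | intermediate
7 | C8 triethylsilyl ether of 6 | CC1=CC[C@@H]([C@@H](O[Si](CC)(CC)CC)C1=O)C(COCc2ccc(OC)cc2)=C | intermediate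
8 | trimethylsilylacetylene | C[Si](C)(C)C#C | starting material
9 | lithium C3 alkoxide from acetylide addition to 7 | CC[Si](CC)(CC)O[C@H]1[C@@]([O-])(C#C[Si](C)(C)C)C(C)=CC[C@@H]1C(COCc2ccc(OC)cc2)=C.[Li+] | intermediate (not isolated)
10 | C3 methyl ether; C3 (trimethylsilyl)ethynyl trans and OMe cis to the C7 side chain; C8–OTES | CC[Si](CC)(CC)O[C@H]1[C@@](OC)(C#C[Si](C)(C)C)C(C)=CC[C@@H]1C(COCc2ccc(OC)cc2)=C | intermediate
11 | C8 secondary alcohol | O[C@H]1[C@@](OC)(C#C[Si](C)(C)C)C(C)=CC[C@@H]1C(COCc2ccc(OC)cc2)=C | intermediate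
12 | C8 ketone | O=C1[C@@](OC)(C#C[Si](C)(C)C)C(C)=CC[C@@H]1C(COCc2ccc(OC)cc2)=C | intermediate
13 | 1-propynylmagnesium bromide | CC#C[Mg]Br | starting material
14 | C8 tertiary alcohol; OH trans and propynyl cis to the C7 side chain | O[C@@]1(C#CC)[C@@](OC)(C#C[Si](C)(C)C)C(C)=CC[C@@H]1C(COCc2ccc(OC)cc2)=C | intermediate
15 | C15 allylic alcohol | O[C@@]1(C#CC)[C@@](OC)(C#C[Si](C)(C)C)C(CO)=CC[C@@H]1C(COCc2ccc(OC)cc2)=C | intermediate (not isolated)
16 | C15 enal | O[C@@]1(C#CC)[C@@](OC)(C#C[Si](C)(C)C)C(C=O)=CC[C@@H]1C(COCc2ccc(OC)cc2)=C | intermediate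
17 | C15 trimethylsilyl dienol ether (C15=C4, C5=C6) with C8–OTMS | C[Si](C)(C)O[C@@]1(C#CC)[C@@](OC)(C#C[Si](C)(C)C)C(=CO[Si](C)(C)C)C=C[C@@H]1C(COCc2ccc(OC)cc2)=C | intermediate (not isolated)
18 | 6-hydroxy enal; C6–OH trans to the C7 side chain (expected epimer) | O[C@@]1(C#CC)[C@@](OC)(C#C[Si](C)(C)C)C(C=O)=C[C@@H](O)[C@@H]1C(COCc2ccc(OC)cc2)=C | intermediate
19 | 6-oxo enal | O[C@@]1(C#CC)[C@@](OC)(C#C[Si](C)(C)C)C(C=O)=CC(=O)[C@@H]1C(COCc2ccc(OC)cc2)=C | intermediate (not isolated)
20 | 6,8,15-triol; C6–OH cis to the C7 side chain | O[C@@]1(C#CC)[C@@](OC)(C#C[Si](C)(C)C)C(CO)=C[C@H](O)[C@@H]1C(COCc2ccc(OC)cc2)=C | intermediate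
21 | 6,15-bis-TBS ether | O[C@@]1(C#CC)[C@@](OC)(C#C[Si](C)(C)C)C(CO[Si](C)(C)C(C)(C)C)=C[C@H](O[Si](C)(C)C(C)(C)C)[C@@H]1C(COCc2ccc(OC)cc2)=C | intermediate
22 | terminal alkyne (C3 ethynyl) | O[C@@]1(C#CC)[C@@](OC)(C#C)C(CO[Si](C)(C)C(C)(C)C)=C[C@H](O[Si](C)(C)C(C)(C)C)[C@@H]1C(COCc2ccc(OC)cc2)=C | intermediate
23 | C3 (E)-2-(tributylstannyl)vinyl compound | O[C@@]1(C#CC)[C@@](OC)(/C=C/[Sn](CCCC)(CCCC)CCCC)C(CO[Si](C)(C)C(C)(C)C)=C[C@H](O[Si](C)(C)C(C)(C)C)[C@@H]1C(COCc2ccc(OC)cc2)=C | intermediate
24 | cyclic sodium alkoxy(alkenyl)alanate (O8–Al–C10) | [Na+].COCCO[Al-]1(OCCOC)O[C@@]2(C=C1C)[C@@](OC)(/C=C/[Sn](CCCC)(CCCC)CCCC)C(CO[Si](C)(C)C(C)(C)C)=C[C@H](O[Si](C)(C)C(C)(C)C)[C@@H]2C(COCc3ccc(OC)cc3)=C | intermediate (not isolated)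
25 | bis(alkenyl iodide); C3 (E)-2-iodovinyl; C8 (Z)-2-iodoprop-1-enyl | O[C@@]1(/C=C(/C)I)[C@@](OC)(/C=C/I)C(CO[Si](C)(C)C(C)(C)C)=C[C@H](O[Si](C)(C)C(C)(C)C)[C@@H]1C(COCc2ccc(OC)cc2)=C | intermediate
26 | oxy-Cope precursor; C3 (E)-2-(PMB-oxy)vinyl; C8 (Z)-2-(PMB-oxy)prop-1-enyl | O[C@@]1(/C=C(/C)OCc2ccc(OC)cc2)[C@@](OC)(/C=C/OCc2ccc(OC)cc2)C(CO[Si](C)(C)C(C)(C)C)=C[C@H](O[Si](C)(C)C(C)(C)C)[C@@H]1C(COCc2ccc(OC)cc2)=C | intermediate
27 | potassium alkoxide of 26 | [K+].[O-][C@@]1(/C=C(/C)OCc2ccc(OC)cc2)[C@@](OC)(/C=C/OCc2ccc(OC)cc2)C(CO[Si](C)(C)C(C)(C)C)=C[C@H](O[Si](C)(C)C(C)(C)C)[C@@H]1C(COCc2ccc(OC)cc2)=C | intermediate (not isolated)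
28 | potassium C8 enolate (C8=C9) of the ten-membered ring | [K+].[O-]C1=C[C@@](C)(OCc2ccc(OC)cc2)[C@@H](OCc2ccc(OC)cc2)/C=C(OC)/C(CO[Si](C)(C)C(C)(C)C)=C\[C@H](O[Si](C)(C)C(C)(C)C)[C@@H]1C(COCc2ccc(OC)cc2)=C | intermediate (not isolated)
29 | ten-membered C8 ketone; (2Z,4Z)-diene; C2=C3 methyl enol ether | O=C1C[C@@](C)(OCc2ccc(OC)cc2)[C@@H](OCc2ccc(OC)cc2)/C=C(OC)/C(CO[Si](C)(C)C(C)(C)C)=C\[C@H](O[Si](C)(C)C(C)(C)C)[C@@H]1C(COCc2ccc(OC)cc2)=C | intermediate
30 | C8 alcohol; OH cis to the C7 side chain | O[C@@H]1C[C@@](C)(OCc2ccc(OC)cc2)[C@@H](OCc2ccc(OC)cc2)/C=C(OC)/C(CO[Si](C)(C)C(C)(C)C)=C\[C@H](O[Si](C)(C)C(C)(C)C)[C@@H]1C(COCc2ccc(OC)cc2)=C | intermediate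
31 | tiglic acid | C/C=C(\C)C(=O)O | starting material
32 | C8 tiglate | C/C=C(\C)C(=O)O[C@@H]1C[C@@](C)(OCc2ccc(OC)cc2)[C@@H](OCc2ccc(OC)cc2)/C=C(OC)/C(CO[Si](C)(C)C(C)(C)C)=C\[C@H](O[Si](C)(C)C(C)(C)C)[C@@H]1C(COCc2ccc(OC)cc2)=C | intermediate
33 | C3 ketone (4Z-enone) | C/C=C(\C)C(=O)O[C@@H]1C[C@@](C)(OCc2ccc(OC)cc2)[C@@H](OCc2ccc(OC)cc2)CC(=O)/C(CO[Si](C)(C)C(C)(C)C)=C\[C@H](O[Si](C)(C)C(C)(C)C)[C@@H]1C(COCc2ccc(OC)cc2)=C | intermediate
34 | 1,10,12-triol | C/C=C(\C)C(=O)O[C@@H]1C[C@@](C)(O)[C@@H](O)CC(=O)/C(CO[Si](C)(C)C(C)(C)C)=C\[C@H](O[Si](C)(C)C(C)(C)C)[C@@H]1C(CO)=C | intermediate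
35 | 1,3-diketone 12-aldehyde with free C10–OH | C/C=C(\C)C(=O)O[C@@H]1C[C@@](C)(O)C(=O)CC(=O)/C(CO[Si](C)(C)C(C)(C)C)=C\[C@H](O[Si](C)(C)C(C)(C)C)[C@@H]1C(C=O)=C | intermediate (not isolated)
36 | furanone 12-aldehyde | C/C=C(\C)C(=O)O[C@@H]1C[C@@]2(C)OC(=CC2=O)/C(CO[Si](C)(C)C(C)(C)C)=C\[C@H](O[Si](C)(C)C(C)(C)C)[C@@H]1C(C=O)=C | intermediate
37 | furanone 12-carboxylic acid | C/C=C(\C)C(=O)O[C@@H]1C[C@@]2(C)OC(=CC2=O)/C(CO[Si](C)(C)C(C)(C)C)=C\[C@H](O[Si](C)(C)C(C)(C)C)[C@@H]1C(C(=O)O)=C | intermediate
38 | 6,15-dihydroxy 12-acid | C/C=C(\C)C(=O)O[C@@H]1C[C@@]2(C)OC(=CC2=O)/C(CO)=C\[C@H](O)[C@@H]1C(C(=O)O)=C | intermediate (not isolated)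
39 | CNP0269689.6 | C=C1C(=O)O[C@H]2/C=C(/CO)C3=CC(=O)[C@@](C)(C[C@@H](OC(=O)/C(C)=C/C)[C@@H]12)O3 | target

**Totals**

Total step count: 24. Longest linear sequence: 24 steps, from (S)-carvone 1 to 39.

**Steps most likely to fail**

Step 17 (key step). The potassium enolate may expel the C10 4-methoxybenzyloxide (E1cB), the alkoxide may fragment heterolytically instead of rearranging, or the C7 2-propenyl arm may enter the [3,3] shift in place of the C2=C1 arm. The fallback is a neutral siloxy-Cope rearrangement, which involves no alkoxide or enolate. It sets out from 26, which is silylated with N-(trimethylsilyl)imidazole to the C8 trimethylsilyl ether F1. F1 is heated in 1,2-dichlorobenzene at about 180 °C and should rearrange through the same chair to the trimethylsilyl enol ether F2. Cleavage with TBAF buffered by acetic acid at −78 °C then gives ketone 29, where the route is rejoined.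

Step 16. Under hot carbonate the 1,5-dien-3-ol may rearrange or decompose prematurely, and C–O coupling at the hindered trisubstituted iodide may stall. The fallback avoids heat and strong base at the ether-forming stage. It sets out from 25, which is converted by Miyaura borylation (bis(pinacolato)diboron, PdCl2(dppf), KOAc, dioxane) into the bis(pinacol boronate) F3. Copper(II) acetate-promoted oxidative coupling of F3 with alcohol 3 (Et3N, molecular sieves, air, rt; Chan–Lam type) then gives 26 with retention of both alkene geometries, where the route is rejoined.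

Step 18. Hydride addition to the conformationally mobile ten-membered ketone may show poor or reversed facial selectivity. The fallback sets the C8 configuration by inversion. It sets out from 29: the C8-epimeric alcohol F4 (the other reduction product, or the main one with a small hydride) is esterified with tiglic acid 31 under Mitsunobu conditions (PPh3, DIAD, THF, 0 °C). This gives tiglate 32 directly, where the route is rejoined.

**Further compounds**

F1 | step 17 | C8 trimethylsilyl ether of 26 | C[Si](C)(C)O[C@@]1(/C=C(/C)OCc2ccc(OC)cc2)[C@@](OC)(/C=C/OCc2ccc(OC)cc2)C(CO[Si](C)(C)C(C)(C)C)=C[C@H](O[Si](C)(C)C(C)(C)C)[C@@H]1C(COCc2ccc(OC)cc2)=C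
F2 | step 17 | trimethylsilyl enol ether (C8=C9) of ketone 29 | C[Si](C)(C)OC1=C[C@@](C)(OCc2ccc(OC)cc2)[C@@H](OCc2ccc(OC)cc2)/C=C(OC)/C(CO[Si](C)(C)C(C)(C)C)=C\[C@H](O[Si](C)(C)C(C)(C)C)[C@@H]1C(COCc2ccc(OC)cc2)=C
F3 | step 16 | bis(pinacol boronate) corresponding to 25 | O[C@@]1(/C=C(/C)B2OC(C)(C)C(C)(C)O2)[C@@](OC)(/C=C/B2OC(C)(C)C(C)(C)O2)C(CO[Si](C)(C)C(C)(C)C)=C[C@H](O[Si](C)(C)C(C)(C)C)[C@@H]1C(COCc2ccc(OC)cc2)=C
F4 | step 18 | C8 epimer of alcohol 30 | O[C@H]1C[C@@](C)(OCc2ccc(OC)cc2)[C@@H](OCc2ccc(OC)cc2)/C=C(OC)/C(CO[Si](C)(C)C(C)(C)C)=C\[C@H](O[Si](C)(C)C(C)(C)C)[C@@H]1C(COCc2ccc(OC)cc2)=C
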